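**Retrosynthetic overview**
- The target is the desilylated form of a silyl-protected C6 ester, made from a 4,6-diol and protected 4-hydroxybenzoic acid. The diol comes from a bicyclic β-hydroxy ketone by hydroxyl-directed reduction at C6.
- Key disconnection: the cyclopentane is cut at C1–C2 and C4–C5. A zinc homoenolate of an isopropyl ketone (from a cyclopropanol) adds to the β-carbon of a cycloheptadienone, joining two carbonyl β-carbons, and the resulting enolate closes C4–C5 by aldol.
- The dienone comes from a meso oxabicyclic ketone by enantioselective deprotonation and opening of the oxygen bridge. This reveals the C8 carbinol, the C9=C10 alkene and the enone together.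
- The oxabicycle comes from 2,5-dimethylfuran and trichloroacetone by oxyallyl-cation (4+3) cycloaddition.
- Ring order: seven-membered ring first (step 1), five-membered ring second (step 5).

Numbering used in the text (daucane): five-membered ring C1(Me)–C2–C3–C4(OH, iPr)–C5(H); seven-membered ring C5–C6(O)–C7–C8(Me, O)–C9=C10–C1.

Assumption: the sense of induction of the chiral lithium amide (step 2) and of the chiral carbene ligand (step 5) is taken by analogy with their use on related ketones and enones; both are available as either antipode, and the one giving the drawn configuration is meant.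

**Step 1**
Reactants: 1 2,5-dimethylfuran; 2 1,1,3-trichloropropan-2-one
Product: 4 (1R,5S)-1,5-dimethyl-8-oxabicyclo[3.2.1]oct-6-en-3-one, via dichloro cycloadduct 3 (not isolated)
Conditions: NaOCH2CF3, CF3CH2OH, 0 °C → rt; then Zn/Cu couple, NH4Cl, MeOH, rt
Reagents that add atoms: none
Why: (4+3) cycloaddition in which base turns 2 into a chlorinated oxyallyl (α-keto) cation whose two α-carbons bond to C2 and C5 of the furan; the oxygen bridge forces both methyl-bearing bridgeheads cis (meso product), and zinc then removes both chlorines reductively.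

**Step 2**
Reactants: 4 (1R,5S)-1,5-dimethyl-8-oxabicyclo[3.2.1]oct-6-en-3-one
Product: 6 triethyl{[(1R,5R)-1,5-dimethyl-8-oxabicyclo[3.2.1]octa-2,6-dien-3-yl]oxy}silane, via lithium enolate 5 (not isolated)
Conditions: (R,R)-bis(1-phenylethyl)amine, n-BuLi, LiCl, THF, −100 °C; Et3SiCl, −100 → −40 °C
Reagents that add atoms: chlorotriethylsilane CC[Si](Cl)(CC)CC
Why: Asymmetric deprotonation of a meso ketone by a C2-symmetric chiral lithium amide (LiCl-assisted), which removes a proton from the methylene next to the 5S bridgehead, so that the bridgehead remote from the enol double bond (future C8) is the one that will keep its oxygen.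

**Step 3**
Reactants: 6 triethyl{[(1R,5R)-1,5-dimethyl-8-oxabicyclo[3.2.1]octa-2,6-dien-3-yl]oxy}silane
Product: 7 (6R)-3,6-dimethyl-6-[(triethylsilyl)oxy]cyclohepta-2,4-dien-1-one
Conditions: Et3SiOTf (5 mol%), CH2Cl2, −78 °C, 30 min; Et3N quench
Reagents that add atoms: none
Why: Lewis-acid-catalysed ring opening (vinylogous retro-oxa-Michael of the silyl enol ether with O-to-O silyl transfer) gives the enone, the C9=C10 alkene and the tertiary silyl ether; the C8–O bond is never broken, so C8 keeps the configuration fixed in step 2 (6R in 7), and low temperature with catalytic acid stops before loss of silanol to the tropone.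

**Step 4**
Reactants: 8 methyl 2-methylpropanoate
Product: 9 1-(propan-2-yl)cyclopropan-1-ol
Conditions: EtMgBr (2.4 equiv), Ti(OiPr)4 (0.2 equiv), Et2O, 0 °C → rt; aq NH4Cl
Reagents that add atoms: ethylmagnesium bromide CC[Mg]Br
Why: Kulinkovich cyclopropanation, in which the titanacyclopropane formed from EtMgBr and Ti(OiPr)4 adds twice to the ester carbonyl; no stereocentre is formed.

**Step 5**
Reactants: 7 (6R)-3,6-dimethyl-6-[(triethylsilyl)oxy]cyclohepta-2,4-dien-1-one; 9 1-(propan-2-yl)cyclopropan-1-ol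
Product: 12 (3R,3aR,6R,8aR)-3-hydroxy-6,8a-dimethyl-3-(propan-2-yl)-6-[(triethylsilyl)oxy]-2,3,3a,5,6,8a-hexahydroazulen-4(1H)-one, via zinc bis-homoenolate 10 (not isolated), via zinc enolate 11 (not isolated)
Conditions: Et2Zn (1.5 equiv), 9 (3.0 equiv), THF, 0 → 40 °C; then Cu(OTf)2 (5 mol%), 1-[(2S)-1-hydroxy-4-methylpentan-2-yl]-3-(2,4,6-trimethylphenyl)-4,5-dihydroimidazolium hexafluorophosphate (6 mol%), 7, Et2O, −30 → 25 °C, then 35 °C, 6 h; aq NH4Cl
Reagents that add atoms: none
Why: Proposed new method: diethylzinc turns 9 into the ring-opened zinc homoenolate 10 (β-carbon elimination of the zinc cyclopropoxide), and a carbene–copper catalyst transfers its β-keto-alkyl group to C1 of 7, joining two carbonyl β-carbons (closest known reactions: carbene–copper-catalysed conjugate addition of dialkylzincs to 3-methylcyclohept-2-enone forming a quaternary centre, and conjugate addition of zinc homoenolates to enones); attack at C9 (1,6) is held back because C9 is neopentylic beside the silyloxy-bearing C8 and the carbene ligand favours early C–C bond formation at C1; the ligand, not the remote C8 centre, picks the face of C1 (1R); zinc enolate 11 then closes C4–C5 by a 5-exo aldol through a zinc-bridged transition state that puts the hydroxyl cis to C6 and the isopropyl group away from it; the closure is kinetically cis-fused, but the zinc aldolate forms reversibly, so at 35 °C the mixture is expected to settle to the trans-fused, hydrogen-bonded ketol (4R,5R), the fusion favoured at equilibrium in hydroazulen-4-ones and not penalised here because the angular methyl has no syn-axial hydrogen on trigonal C6 and C9.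

**Step 6**
Reactants: 12 (3R,3aR,6R,8aR)-3-hydroxy-6,8a-dimethyl-3-(propan-2-yl)-6-[(triethylsilyl)oxy]-2,3,3a,5,6,8a-hexahydroazulen-4(1H)-one
Product: 13 (3R,3aS,4S,6R,8aR)-6,8a-dimethyl-3-(propan-2-yl)-6-[(triethylsilyl)oxy]-1,2,3,3a,4,5,6,8a-octahydroazulene-3,4-diol
Conditions: Me4NBH(OAc)3 (5 equiv), MeCN/AcOH 1:1, −30 °C, 18 h; aq NaHCO3
Reagents that add atoms: none
Why: Evans–Saksena-type directed reduction, in which the acetoxyborohydride exchanges onto the tertiary C4 hydroxyl and delivers hydride intramolecularly; in the trans-fused skeleton O4 lies on the β-face next to C6, so hydride enters from β and the new hydroxyl is α (6S, 1,3-anti to O4), while the silyl ether at C8 cannot direct.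

**Step 7**
Reactants: 13 (3R,3aS,4S,6R,8aR)-6,8a-dimethyl-3-(propan-2-yl)-6-[(triethylsilyl)oxy]-1,2,3,3a,4,5,6,8a-octahydroazulene-3,4-diol; 14 4-[(tert-butyldimethylsilyl)oxy]benzoic acid
Product: 15 (3R,3aS,4S,6R,8aR)-3-hydroxy-6,8a-dimethyl-3-(propan-2-yl)-6-[(triethylsilyl)oxy]-1,2,3,3a,4,5,6,8a-octahydroazulen-4-yl 4-[(tert-butyldimethylsilyl)oxy]benzoate
Conditions: DCC (1.5 equiv), DMAP (0.3 equiv), CH2Cl2, 0 °C → rt
Reagents that add atoms: none
Why: Steglich esterification acylates only the secondary C6 hydroxyl (the C4 hydroxyl is tertiary and hindered, C8 is silylated), with retention at C6 because its C–O bond is not touched.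

**Step 8**
Reactants: 15 (3R,3aS,4S,6R,8aR)-3-hydroxy-6,8a-dimethyl-3-(propan-2-yl)-6-[(triethylsilyl)oxy]-1,2,3,3a,4,5,6,8a-octahydroazulen-4-yl 4-[(tert-butyldimethylsilyl)oxy]benzoate
Product: 16 (3R,3aS,4S,6R,8aR)-3,6-dihydroxy-6,8a-dimethyl-3-(propan-2-yl)-1,2,3,3a,4,5,6,8a-octahydroazulen-4-yl 4-hydroxybenzoate
Conditions: Bu4NF (3 equiv), AcOH (3 equiv), THF, 0 °C → rt
Reagents that add atoms: none
Why: Fluoride desilylation cleaves the aryl silyl ether and the tertiary triethylsilyl ether, while acetic acid buffering keeps the benzoate and the acid-sensitive tertiary allylic alcohol intact; no stereocentre is involved.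

**Compound list**
1 | 2,5-dimethylfuran | Cc1ccc(C)o1 | starting material
2 | 1,1,3-trichloropropan-2-one | ClCC(=O)C(Cl)Cl | starting material
3 | 2,4-dichloro-1,5-dimethyl-8-oxabicyclo[3.2.1]oct-6-en-3-one (cis-bridged; chlorine-bearing carbons as epimer mixture) | O=C1C(Cl)[C@@]2(C)C=C[C@@](C)(C1Cl)O2 | intermediate (not isolated)
4 | (1R,5S)-1,5-dimethyl-8-oxabicyclo[3.2.1]oct-6-en-3-one (meso) | O=C1C[C@@]2(C)C=C[C@@](C)(C1)O2 | intermediate
5 | lithium (1R,5R)-1,5-dimethyl-8-oxabicyclo[3.2.1]octa-2,6-dien-3-olate | [Li]OC1=C[C@@]2(C)C=C[C@@](C)(C1)O2 | intermediate (not isolated)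
6 | triethyl{[(1R,5R)-1,5-dimethyl-8-oxabicyclo[3.2.1]octa-2,6-dien-3-yl]oxy}silane | CC[Si](CC)(CC)OC1=C[C@@]2(C)C=C[C@@](C)(C1)O2 | intermediate
7 | (6R)-3,6-dimethyl-6-[(triethylsilyl)oxy]cyclohepta-2,4-dien-1-one | O=C1C=C(C)C=C[C@@](C)(C1)O[Si](CC)(CC)CC | intermediate
8 | methyl 2-methylpropanoate | COC(=O)C(C)C | starting material
9 | 1-(propan-2-yl)cyclopropan-1-ol | CC(C)C1(O)CC1 | intermediate
10 | bis(4-methyl-3-oxopentyl)zinc | CC(C)C(=O)CC[Zn]CCC(=O)C(C)C | intermediate (not isolated)
11 | {[(3R,6R)-3,6-dimethyl-3-(4-methyl-3-oxopentyl)-6-[(triethylsilyl)oxy]cyclohepta-1,4-dien-1-yl]oxy}(4-methyl-3-oxopentyl)zinc | CC(C)C(=O)CC[C@]1(C)C=C[C@](C)(O[Si](CC)(CC)CC)CC(O[Zn]CCC(=O)C(C)C)=C1 | intermediate (not isolated)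
12 | (3R,3aR,6R,8aR)-3-hydroxy-6,8a-dimethyl-3-(propan-2-yl)-6-[(triethylsilyl)oxy]-2,3,3a,5,6,8a-hexahydroazulen-4(1H)-one (trans-fused; 1β-Me, 4β-OH, 5α-H, 8α-OSiEt3) | CC(C)[C@]1(O)CC[C@]2(C)C=C[C@](C)(O[Si](CC)(CC)CC)CC(=O)[C@H]21 | intermediate
13 | (3R,3aS,4S,6R,8aR)-6,8a-dimethyl-3-(propan-2-yl)-6-[(triethylsilyl)oxy]-1,2,3,3a,4,5,6,8a-octahydroazulene-3,4-diol | CC(C)[C@]1(O)CC[C@]2(C)C=C[C@](C)(O[Si](CC)(CC)CC)C[C@H](O)[C@H]21 | intermediate
14 | 4-[(tert-butyldimethylsilyl)oxy]benzoic acid | CC(C)(C)[Si](C)(C)Oc1ccc(cc1)C(=O)O | starting material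
15 | (3R,3aS,4S,6R,8aR)-3-hydroxy-6,8a-dimethyl-3-(propan-2-yl)-6-[(triethylsilyl)oxy]-1,2,3,3a,4,5,6,8a-octahydroazulen-4-yl 4-[(tert-butyldimethylsilyl)oxy]benzoate | CC(C)[C@]1(O)CC[C@]2(C)C=C[C@](C)(O[Si](CC)(CC)CC)C[C@H](OC(=O)c3ccc(O[Si](C)(C)C(C)(C)C)cc3)[C@H]21 | intermediate
16 | (3R,3aS,4S,6R,8aR)-3,6-dihydroxy-6,8a-dimethyl-3-(propan-2-yl)-1,2,3,3a,4,5,6,8a-octahydroazulen-4-yl 4-hydroxybenzoate | CC(C)[C@]1(O)CC[C@]2(C)C=C[C@](C)(O)C[C@H](OC(=O)c3ccc(O)cc3)[C@H]21 | target

**Step count**
Total: 8 steps. Longest linear sequence: 7 steps (1 → 2 → 3 → 5 → 6 → 7 → 8); step 4 is a one-step side branch.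

**Steps most likely to fail, with fallbacks**

Step 5 (highest risk). Three selectivities ride on one operation: 1,4- versus 1,6-addition, the face of C1, and trans ring fusion by aldolate equilibration. The fallback sets out from 9 and 7 and comes back at 12. It separates the C–C bond formation from the ring closure and uses a Grignard reagent, for which carbene–copper catalysis gives 1,4-addition to dienones with quaternary-centre formation. Cyclopropanol 9 is opened with N-bromosuccinimide (CH2Cl2, 0 °C) to 1-bromo-4-methylpentan-3-one F1. Ketalisation (ethane-1,2-diol, TsOH, benzene, water removal) gives 2-(2-bromoethyl)-2-(propan-2-yl)-1,3-dioxolane F2. Magnesium in THF converts it into {2-[2-(propan-2-yl)-1,3-dioxolan-2-yl]ethyl}magnesium bromide F3. F3 is added to 7 with Cu(OTf)2 and the same imidazolinium ligand in Et2O at −30 °C to give (3S,6R)-3,6-dimethyl-3-{2-[2-(propan-2-yl)-1,3-dioxolan-2-yl]ethyl}-6-[(triethylsilyl)oxy]cyclohept-4-en-1-one F4. Neutral ketal cleavage (CeCl3·7H2O, NaI, MeCN) gives (3S,6R)-3,6-dimethyl-3-(4-methyl-3-oxopentyl)-6-[(triethylsilyl)oxy]cyclohept-4-en-1-one F5. F5 is closed under equilibrating aldol conditions (catalytic KOH, MeOH, 0 °C) to 12.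

Step 3. The Lewis acid may carry the ring opening on to 3,6-dimethyltropone by loss of silanol. The fallback sets out from enolate 5 and comes back at 7. The silyl chloride is left out and 5 is warmed to 0 °C so that the enolate itself expels the bridging alkoxide (anionic retro-oxa-Michael, no Lewis acid present). NH4Cl work-up gives (6R)-6-hydroxy-3,6-dimethylcyclohepta-2,4-dien-1-one F6. F6 is silylated (Et3SiOTf, 2,6-lutidine, CH2Cl2, −78 °C) to 7.

Step 6. Exchange of the borohydride onto a hindered, hydrogen-bonded tertiary hydroxyl may be slow, and external hydride could then enter from the α-face. The fallback sets out from 12 and comes back at 15. Reduction with NaBH4 and CeCl3·7H2O in MeOH at −78 °C is used, and the 6β-alcohol (3R,3aS,4R,6R,8aR)-6,8a-dimethyl-3-(propan-2-yl)-6-[(triethylsilyl)oxy]-1,2,3,3a,4,5,6,8a-octahydroazulene-3,4-diol F7 is taken on. F7 is esterified with inversion by a Mitsunobu reaction with 14 (PPh3, DIAD, toluene, 0 °C → rt), which gives 15 directly.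

**Further compounds**
F1 | step 5 | 1-bromo-4-methylpentan-3-one | CC(C)C(=O)CCBr
F2 | step 5 | 2-(2-bromoethyl)-2-(propan-2-yl)-1,3-dioxolane | CC(C)C1(CCBr)OCCO1
F3 | step 5 | {2-[2-(propan-2-yl)-1,3-dioxolan-2-yl]ethyl}magnesium bromide | CC(C)C1(CC[Mg]Br)OCCO1
F4 | step 5 | (3S,6R)-3,6-dimethyl-3-{2-[2-(propan-2-yl)-1,3-dioxolan-2-yl]ethyl}-6-[(triethylsilyl)oxy]cyclohept-4-en-1-one | CC(C)C1(CC[C@]2(C)C=C[C@](C)(O[Si](CC)(CC)CC)CC(=O)C2)OCCO1
F5 | step 5 | (3S,6R)-3,6-dimethyl-3-(4-methyl-3-oxopentyl)-6-[(triethylsilyl)oxy]cyclohept-4-en-1-one | CC(C)C(=O)CC[C@]1(C)C=C[C@](C)(O[Si](CC)(CC)CC)CC(=O)C1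
F6 | step 3 | (6R)-6-hydroxy-3,6-dimethylcyclohepta-2,4-dien-1-one | O=C1C=C(C)C=C[C@](C)(O)C1
F7 | step 6 | (3R,3aS,4R,6R,8aR)-6,8a-dimethyl-3-(propan-2-yl)-6-[(triethylsilyl)oxy]-1,2,3,3a,4,5,6,8a-octahydroazulene-3,4-diol | CC(C)[C@]1(O)CC[C@]2(C)C=C[C@](C)(O[Si](CC)(CC)CC)C[C@@H](O)[C@H]21
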